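All runs are calculated for substances that don't exist; noise was put on by code.

Percentage points are the unit to watch in this flask: one reading scatters by 2 percentage points, and the answer turns on a few of them.

all flasks: starting material 0.20 M

| charge | reagent | remark | time |
|---|---|---|---|
| Thursday's | 0.30 M | run made earlier |  |
| Friday's | 1.2 M | run made earlier |  |
| flask | 0.600 M |  | 10 h |

| run | time / h | target / % | isomer of the product / % |
|---|---|---|---|
| Thursday's | 0.500 | 43 | 28 |
| Thursday's | 1.50 | 35 | 32 |
| Thursday's | 3.00 | 36 | 39 |
| Thursday's | 4.00 | 37 | 39 |
| Thursday's | 6.00 | 38 | 36 |
| Thursday's | 8.00 | 34 | 37 |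
| Friday's | 1.33 | 53 | 43 |
| Friday's | 2.50 | 46 | 45 |
| Friday's | 4.00 | 52 | 50 |
| Friday's | 5.00 | 43 | 45 |
| Friday's | 6.00 | 49 | 42 |
| Friday's | 8.00 | 50 | 45 |

(each reading ± 2 percentage points)

* share of target in target plus isomer of the product at 30 s
* share of target in target plus isomer of the product at 10 h

- the numbers in the tables scatter by 2 percentage points (one standard deviation)
- steps thought possible: starting material + reagent <-> target; starting material + reagent <-> isomer of the product

Thursday's and Friday's runs differ in their reagent, 0.30 M against 1.2 M. We average the level readings, from 3.00 h on Thursday and from 2.50 h on Friday. Target plus isomer of the product then stands at 74.0 % on Thursday and 93.4 % on Friday, while the target's share is 49.0 % and 51.4 %. Because each step takes up one starting material and one reagent, the same free [starting material][reagent] stands behind both products at the plateau and cancels from their ratio, so the total moved by 19 points and the share by less, 2.4 points.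

Pooled, the readings give 50.5 % for the plateau share, target over target plus isomer of the product once the amounts stop moving. Thursday's first reading, at 0.500 h, shows a higher share, 60.6 %: kinetic control first, thermodynamic control later. For the flask we therefore reckon 50.5 % at 10 h, later than Thursday's level began, and at 30 s a share near or above that first reading, as an estimate and not a bound.

The forecast gives 70 % (61 % to 82 %) at 30 s and 50.5 % (49 % to 52.5 %) at 10 h, holding that “the equilibrium ratio does not depend on reagent”.

The flask gives 65.1 % at 30 s and 51.1 % at 10 h.

    starting material + reagent ⇌ target (K = 8.07 L mol⁻¹, k = 0.00510 L mol⁻¹ s⁻¹)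
    starting material + reagent ⇌ isomer of the product (K = 7.72 L mol⁻¹, k = 0.00272 L mol⁻¹ s⁻¹)

In the flask, the isomer of the product goes back with a half-life of 0.55 h, short against 10 h. Our plateau share, applied to the flask's 87.1 % of product at 10 h, gives 43.9 % of target, and the flask holds 44.5 %. In a neighbouring flask with 0.15 M of reagent, the plateau share again gives 50.5 %; the computed share there at 10 h is 51.1 %, with target at 24.0 % and isomer of the product at 23.0 %.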